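**Retrosynthetic overview**

- The A-ring 2′-OH sits ortho to the ketone, so this oxygen, the carbonyl carbon, Cα and Cβ of the enone can be drawn as the pyranone ring (O1–C2=C3–C4=O) of a 7-acyloxychromone, in which C2 (the future Cβ) is an acceptor carbon.
- Key disconnection: the bond between B-ring C1 and Cβ. It is made by Rh(I)-catalysed conjugate arylation of the chromone C2 with a B-ring arylboronate. In the same flask, hydroxide removes both acyl groups and opens the O1–C2 bond of the resulting flavanone (E1cB, assisted by the B-ring 4-OH para to C2) to give the (E)-chalcone.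
- The B-ring boronate comes from 4-bromo-2-methoxyphenol by ortho C-prenylation, acetylation and Miyaura borylation. The acceptor comes from 7-hydroxychromone by pivaloylation.
- No ring is formed in the route. Both benzene rings are purchased, and the only ring event is the opening of the temporary pyranone ring in the key step.

Key step: step 5

Remark: abyssinone D has no stereocentre, so "single stereoisomer" is read as the (E)-enone; the route has to set only this alkene geometry.

**Step 1**
Reactants: 1 4-bromo-2-methoxyphenol; 2 prenyl bromide (1-bromo-3-methylbut-2-ene)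
Product: 3 4-bromo-2-methoxy-6-(3-methylbut-2-en-1-yl)phenol
Conditions: NaH (1.05 equiv), toluene, 0 °C; then 2, rt to 40 °C; neutral work-up
Reagents that add atoms: prenyl bromide (2), CC(C)=CCBr
Why: In a non-polar medium the tight sodium phenoxide ion pair shields oxygen, so the allylic bromide should alkylate carbon at the only free ortho position (C6; the para position is blocked by bromine), which is the classical ortho C-allylation of alkali phenoxides (Claisen C-alkylation).

**Step 2**
Reactants: 3 4-bromo-2-methoxy-6-(3-methylbut-2-en-1-yl)phenol; 4 acetic anhydride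
Product: 5 4-bromo-2-methoxy-6-(3-methylbut-2-en-1-yl)phenyl acetate
Conditions: Ac2O, Et3N, DMAP (cat.), CH2Cl2, 0 °C to rt
Reagents that add atoms: acetic anhydride (4), CC(=O)OC(C)=O
Why: DMAP-catalysed O-acylation of the hindered phenol should give an electron-withdrawing ester that makes the later arylboronate less prone to protodeboronation and that hydroxide removes in step 5.

**Step 3**
Reactants: 5 4-bromo-2-methoxy-6-(3-methylbut-2-en-1-yl)phenyl acetate; 6 bis(pinacolato)diboron
Product: 7 2-methoxy-6-(3-methylbut-2-en-1-yl)-4-(4,4,5,5-tetramethyl-1,3,2-dioxaborolan-2-yl)phenyl acetate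
Conditions: B2pin2, Pd(dppf)Cl2 (3 mol %), KOAc, 1,4-dioxane, 85 °C
Reagents that add atoms: bis(pinacolato)diboron (6), CC1(C)OB(OC1(C)C)B1OC(C)(C)C(C)(C)O1
Why: Miyaura borylation (oxidative addition into the unhindered C–Br bond, acetate-assisted transmetalation with the diboron, reductive elimination) should proceed with KOAc, a base too weak to cleave the aryl acetate, while the trisubstituted prenyl alkene stays inert.

**Step 4**
Reactants: 8 7-hydroxy-4H-chromen-4-one (7-hydroxychromone); 9 pivaloyl chloride
Product: 10 4-oxo-4H-chromen-7-yl pivalate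
Conditions: PivCl, Et3N, DMAP (cat.), CH2Cl2, 0 °C to rt
Reagents that add atoms: pivaloyl chloride (9), CC(C)(C)C(=O)Cl
Why: Standard DMAP-catalysed acylation of the acidic 7-OH should give a robust ester that keeps this oxygen from becoming a phenoxide, which would switch off the C2 acceptor, and that hydroxide removes in step 5.

**Step 5**
Reactants: 7 2-methoxy-6-(3-methylbut-2-en-1-yl)-4-(4,4,5,5-tetramethyl-1,3,2-dioxaborolan-2-yl)phenyl acetate (limiting); 10 4-oxo-4H-chromen-7-yl pivalate (1.5 equiv)
Product: 13 abyssinone D, via flavanone diester 11 (not isolated), via free flavanone 12 (not isolated)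
Conditions: [Rh(OH)(cod)]2 (3 mol %), 1,4-dioxane/H2O (10:1), 60 °C, Ar; then degassed 2 M aq. KOH, rt; then 1 M HCl, 0 °C, to pH 5
Reagents that add atoms: none
Why: Aryl transfer from boron to Rh(I)–OH gives an aryl-rhodium species that adds across C2=C3 of the chromone with the aryl group at C2 (Hayashi–Miyaura conjugate addition, the known chromone-to-flavanone arylation), and hydrolysis of the oxa-π-allyl rhodium enolate releases racemic flavanone diester 11 and regenerates Rh–OH. Aqueous KOH added to the same flask then cleaves the acetate and the pivalate to give flavanone 12 as its bisphenoxide, in which deprotonation at C3 and the push of the B-ring 4-phenoxide para to C2 expel the A-ring phenoxide O1 (E1cB retro-oxa-Michael opening, the known flavanone-to-2′-hydroxychalcone isomerisation and the reverse of the chalcone isomerase step of flavonoid biosynthesis). No ring is closed; the only ring event is the opening of the temporary pyranone ring, which unveils the 2′-OH and the enone at once. The C2 stereocentre of 11 and 12 is transient and is erased, so an achiral catalyst suffices, and the alkene should form as the E isomer under thermodynamic control of the reversible elimination. The step needs 1,4-regioselectivity at C2, secured by the vinylogous-ester polarisation of the pyranone and the preference of Rh(I) for conjugate over carbonyl addition, and it needs single arylation, secured by keeping the medium base-free until the limiting boronate is consumed and by the poor electrophilicity of the chalcone polyphenoxide in KOH. Cold acidification should return the neutral chalcone, which lacks a 6′-OH and therefore recloses only slowly.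

**Compound list**

1 | 4-bromo-2-methoxyphenol | COc1cc(Br)ccc1O | starting material
2 | prenyl bromide (1-bromo-3-methylbut-2-ene) | CC(C)=CCBr | starting material
3 | 4-bromo-2-methoxy-6-(3-methylbut-2-en-1-yl)phenol | COc1cc(Br)cc(CC=C(C)C)c1O | intermediate
4 | acetic anhydride | CC(=O)OC(C)=O | starting material
5 | 4-bromo-2-methoxy-6-(3-methylbut-2-en-1-yl)phenyl acetate | COc1cc(Br)cc(CC=C(C)C)c1OC(C)=O | intermediate
6 | bis(pinacolato)diboron | CC1(C)OB(OC1(C)C)B1OC(C)(C)C(C)(C)O1 | starting material
7 | 2-methoxy-6-(3-methylbut-2-en-1-yl)-4-(4,4,5,5-tetramethyl-1,3,2-dioxaborolan-2-yl)phenyl acetate | COc1cc(B2OC(C)(C)C(C)(C)O2)cc(CC=C(C)C)c1OC(C)=O | intermediate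
8 | 7-hydroxy-4H-chromen-4-one (7-hydroxychromone) | O=c1ccoc2cc(O)ccc12 | starting material
9 | pivaloyl chloride | CC(C)(C)C(=O)Cl | starting material
10 | 4-oxo-4H-chromen-7-yl pivalate | O=c1ccoc2cc(OC(=O)C(C)(C)C)ccc12 | intermediate
11 | rac-2-[4-acetoxy-3-methoxy-5-(3-methylbut-2-en-1-yl)phenyl]-4-oxochroman-7-yl pivalate (flavanone diester) | COc1cc(C2CC(=O)c3ccc(OC(=O)C(C)(C)C)cc3O2)cc(CC=C(C)C)c1OC(C)=O | intermediate
12 | rac-7-hydroxy-2-[4-hydroxy-3-methoxy-5-(3-methylbut-2-en-1-yl)phenyl]chroman-4-one (free flavanone) | COc1cc(C2CC(=O)c3ccc(O)cc3O2)cc(CC=C(C)C)c1O | intermediate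
13 | abyssinone D, (E)-1-(2,4-dihydroxyphenyl)-3-[4-hydroxy-3-methoxy-5-(3-methylbut-2-en-1-yl)phenyl]prop-2-en-1-one | COc1cc(/C=C/C(=O)c2ccc(O)cc2O)cc(CC=C(C)C)c1O | target

**Step count**

Total steps: 5. Longest linear sequence: 4 (steps 1, 2, 3, 5).

**Steps most likely to fail**

Step 5. Three processes threaten it. The O1–C2 bond may open early (β-oxygen elimination at rhodium or base-induced E1cB) while aryl-rhodium is still present, which would allow a second conjugate arylation. Insertion into the electron-rich vinylogous ester may be slow enough for protodeboronation to win. The chalcone may partly reclose to the flavanone on acidification. The fallback forms the same aryl–vinyl bond by a Mizoroki–Heck reaction; it sets out from aryl bromide 5 and returns at 13. Commercial 2,4-dihydroxybenzaldehyde is treated with MOMCl and i-Pr2NEt to give 2,4-bis(methoxymethoxy)benzaldehyde F1. Vinylmagnesium bromide (THF, −78 °C) gives rac-1-[2,4-bis(methoxymethoxy)phenyl]prop-2-en-1-ol F2. MnO2 in CH2Cl2 oxidises it to the aryl vinyl ketone 1-[2,4-bis(methoxymethoxy)phenyl]prop-2-en-1-one F3. Heck coupling of 5 with F3 (Pd(OAc)2, P(o-tol)3, Et3N, DMF, 90 °C) should give the protected (E)-chalcone 4-{(E)-3-[2,4-bis(methoxymethoxy)phenyl]-3-oxoprop-1-en-1-yl}-2-methoxy-6-(3-methylbut-2-en-1-yl)phenyl acetate F4. Finally, 3 M HCl in MeOH at rt removes both MOM groups and the acetate by methanolysis to give 13.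

Step 1. O-alkylation may compete with C-alkylation in the heterogeneous phenoxide reaction, and the ortho-prenylphenol may cyclise to a chroman if the work-up turns acidic. The fallback installs the prenyl group by a sigmatropic route; it sets out from 1 and returns at 3. Phenol 1 is alkylated with 3-chloro-3-methylbut-1-yne (K2CO3, KI, CuI cat., acetone, reflux) to give 4-bromo-2-methoxy-1-[(2-methylbut-3-yn-2-yl)oxy]benzene F5. Semihydrogenation (H2, Lindlar catalyst, quinoline, EtOAc) gives 4-bromo-2-methoxy-1-[(2-methylbut-3-en-2-yl)oxy]benzene F6. Heating in N,N-diethylaniline at about 130 °C should bring about the aromatic Claisen rearrangement to the only free ortho position and give 3.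

Step 3. The aryl acetate may be cleaved, the product may protodeboronate, or a palladium hydride may move the prenyl double bond into conjugation with the ring. The fallback avoids palladium; it sets out from 3 and returns at 7. Phenol 3 is deprotonated (NaH, THF, 0 °C), subjected to bromine–lithium exchange (t-BuLi, 2.1 equiv, −78 °C) and quenched with 2-isopropoxy-4,4,5,5-tetramethyl-1,3,2-dioxaborolane to give, after NH4Cl work-up, 2-methoxy-6-(3-methylbut-2-en-1-yl)-4-(4,4,5,5-tetramethyl-1,3,2-dioxaborolan-2-yl)phenol F7. Acetylation (Ac2O, Et3N, DMAP cat., CH2Cl2) then gives 7.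

**Further compounds**

F1 | step 5 | 2,4-bis(methoxymethoxy)benzaldehyde | COCOc1ccc(C=O)c(OCOC)c1
F2 | step 5 | rac-1-[2,4-bis(methoxymethoxy)phenyl]prop-2-en-1-ol | COCOc1ccc(C(O)C=C)c(OCOC)c1
F3 | step 5 | 1-[2,4-bis(methoxymethoxy)phenyl]prop-2-en-1-one | COCOc1ccc(C(=O)C=C)c(OCOC)c1
F4 | step 5 | 4-{(E)-3-[2,4-bis(methoxymethoxy)phenyl]-3-oxoprop-1-en-1-yl}-2-methoxy-6-(3-methylbut-2-en-1-yl)phenyl acetate | COCOc1ccc(C(=O)/C=C/c2cc(OC)c(OC(C)=O)c(CC=C(C)C)c2)c(OCOC)c1
F5 | step 1 | 4-bromo-2-methoxy-1-[(2-methylbut-3-yn-2-yl)oxy]benzene | COc1cc(Br)ccc1OC(C)(C)C#C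
F6 | step 1 | 4-bromo-2-methoxy-1-[(2-methylbut-3-en-2-yl)oxy]benzene | COc1cc(Br)ccc1OC(C)(C)C=C
F7 | step 3 | 2-methoxy-6-(3-methylbut-2-en-1-yl)-4-(4,4,5,5-tetramethyl-1,3,2-dioxaborolan-2-yl)phenol | COc1cc(B2OC(C)(C)C(C)(C)O2)cc(CC=C(C)C)c1O
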